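**The ratio.** Start from target over substrate charged: the autumn flask opens at 0.800, with the spring charge of substrate, partner and free catalyst. Ask what a share that high does to the catalyst.

| setting | spring | noon | autumn |
|---|---|---|---|
| substrate | 120 mM | 240 mM | 120 mM |
| partner | 132 mM | 132 mM | 132 mM |
| free catalyst | 6.00 mM | 6.00 mM | 6.00 mM |
| target |  |  | 96.0 mM |
| time |  |  | 170 min |

| run | time / min | [substrate] / mM |
|---|---|---|
| spring run | 21 | 102.2 |
| spring run | 42 | 90.0 |
| spring run | 64 | 81.4 |
| spring run | 85 | 76.4 |
| spring run | 110 | 73.1 |
| spring run | 130 | 71.8 |
| spring run | 150 | 70.4 |
| spring run | 170 | 69.1 |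
| noon run | 21 | 215.6 |
| noon run | 42 | 198.1 |
| noon run | 64 | 187.1 |
| noon run | 85 | 179.4 |
| noon run | 110 | 174.2 |
| noon run | 130 | 172.4 |
| noon run | 150 | 170.6 |
| noon run | 170 | 170.2 |

(scatter of a reading: 0.4 mM)

- reaction order in [substrate] at the outset, round the charge of the spring run, defined at two percent of the substrate turned into target (one fixed amount of target, the same in the runs compared)
- substrate in the autumn run at 170 min, as a share of the substrate charged

- Overall: substrate + partner -> target, with free catalyst as catalyst.
- Constant volume, constant temperature.
- The analysis sees a species whether free or bound.
- "The second partner" is partner.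
- An order is taken over about fifteen percent of the charge, up and down.

**Two falls.** Read the spring run interval by interval. Round 21 min, with target at 0.148 of the charge, the rate falls by 0.0180 min⁻¹. Taking order one in substrate and in partner, their use accounts for 0.0132 min⁻¹, which leaves 0.00474 min⁻¹. Round 64 min, with target at 0.322, the fall is 0.0225 min⁻¹ and the use 0.00727 min⁻¹, which leaves 0.0152 min⁻¹.

The later remainder is larger than the earlier one, so treat it as catalyst loss that quickens as target grows, not as a steady clock. Divide it by the target share to get the loss coefficient, the catalyst loss per minute per unit of target counted as a share of the spring charge: a reading of 0.0472 min⁻¹. Its inverse at a given share is the catalyst life, or deactivation time.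

**The ladder.** Go from fastest to slowest. At its opening share, the autumn flask has a catalyst life of 26.5 min. The spring run, round 64 min, has a life of 65.9 min, which is longer. The spring charge at its mean rate over the first 21 min, 0.00706 min⁻¹ of the charge, would take 142 min, longer still. The spring readings show 0.424 of the charge turned by 170 min.

**My reckoning.** Give the autumn flask that spring mean rate. Since 170 min is longer than its opening life, multiply rate by life: my estimate is that 0.187 of the charge turns and 81.3% of the substrate stays.

The forecast, which differs from my reckoning, gave 59% and an order of 0.52, holding that this “looks like time-based catalyst death”.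

**The flask.** The autumn flask keeps 82.8% of its substrate at 170 min, and the order at the outset of the spring run is 0.67.

    free catalyst + substrate ⇌ catalyst-substrate complex, settled at all times (0.8770 M⁻¹)
    catalyst-substrate complex + partner → target + free catalyst + by-product (15.54 M⁻¹ min⁻¹)
    free catalyst + target → spent catalyst + target (0.4878 M⁻¹ min⁻¹)
    catalyst-substrate complex + substrate ⇌ doubly bound catalyst, settled at all times (13.80 M⁻¹)

Now use the coefficient on the noon run: its target reaches a quarter of its charge at 83.3 min, which is 0.500 of the spring charge, and the catalyst life there reckons to 42.4 min.

The runs stem from a simulated flask on assumed constants; noise was put on by code.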